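**Retrosynthetic overview**

1. The target (tetrahydrofuran O1, C2–C5; dihydrobenzofuran O1', C2', C3', C3a', C4'–C7', C7a') is opened at the C2 benzyl group (hydroboration/B-alkyl Suzuki of a 2-methylidene tetrahydrofuran) and at O1–C2 (5-exo-dig hydroalkoxylation of an anti-1,3-diol alkyne). The diol comes from an anti-aldol of aryl aldehyde 20 (sets C4, C5) and a directed ketone reduction (sets C3).
2. Aldehyde 20 comes from phenol 18 by O-methylation at C7' and acetal hydrolysis at C5'.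
3. The route rests on the benzo ring C3a'–C4'–C5'–C6'–C7'–C7a', whose 1,2,3,5 pattern (C3' on C3a', O1' on C7a', oxygen on C7', carbon on C5') is made in one gold-catalysed isomerisation of a 2,4-disubstituted furan tethered to an ethynyl ether (17 to 18). This step forms C7a'–C3a' and C7'–C6' and moves the furan oxygen to C7'.
4. Ethynyl ether 17 comes from an anti-aldol (sets C3' and C2') of furylacetyl imide 9 with O-benzylvanillin 10. Imide 9 is made from 3-furaldehyde by acetalisation, C5 borylation and coupling with bromoacetate.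
5. Ring order: furan (bought), then dihydrofuran and benzene together (step 10), then tetrahydrofuran (step 19).

Key step: step 10

Assumption: the MgCl2-catalysed anti-aldol reactions (steps 6 and 15) are taken to follow the chelated Z-enolate model, with attack on the face away from the auxiliary benzyl group; the auxiliary enantiomers (R in step 5, S in step 14) are chosen on that basis.

Ar' below means the (2R,3R)-2-[4-(benzyloxy)-3-methoxyphenyl]-7-methoxy-3-{[(triisopropylsilyl)oxy]methyl}-2,3-dihydrobenzofuran-5-yl group of compound 20.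

**Step 1**
Reactants: 1 3-furaldehyde
Product: 2 2-(furan-3-yl)-1,3-dioxolane
Conditions: ethylene glycol, p-TsOH·H2O (cat.), benzene, reflux, Dean–Stark
Reagents that add atoms: ethylene glycol, OCCO
Why: Acid-catalysed acetalisation with azeotropic removal of water masks the future C5' formyl group before any sensitive functionality is present.

**Step 2**
Reactants: 2 2-(furan-3-yl)-1,3-dioxolane
Product: 3 2-[4-(1,3-dioxolan-2-yl)furan-2-yl]-4,4,5,5-tetramethyl-1,3,2-dioxaborolane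
Conditions: B2pin2 (1.0 equiv), [Ir(OMe)(cod)]2 (1.5 mol%), dtbpy (3 mol%), hexane, 25 °C
Reagents that add atoms: bis(pinacolato)diboron, CC1(C)OB(OC1(C)C)B1OC(C)(C)C(C)(C)O1
Why: Iridium-catalysed C–H borylation of a 3-substituted furan is sterically controlled and goes to the free α-position remote from the substituent, which gives the 2,4-disubstituted furan.

**Step 3**
Reactants: 3 furyl pinacolboronate; 4 ethyl bromoacetate
Product: 5 ethyl 2-[4-(1,3-dioxolan-2-yl)furan-2-yl]acetate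
Conditions: Pd(OAc)2 (3 mol%), P(1-naphthyl)3 (9 mol%), K3PO4, THF–H2O, 25 °C
Reagents that add atoms: none
Why: Suzuki–Miyaura-type sp2–sp3 coupling of a heteroaryl boronate with an α-bromo ester proceeds under mild base and places the acetic ester on furan C2.

**Step 4**
Reactants: 5 ethyl furylacetate
Product: 6 2-[4-(1,3-dioxolan-2-yl)furan-2-yl]acetic acid
Conditions: LiOH·H2O, THF–H2O, 0 → 25 °C; citric acid to pH 4, 0 °C
Reagents that add atoms: lithium hydroxide, [Li+].[OH-]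
Why: Saponification of an unhindered ester; the acetal survives base and the brief, cold, weakly acidic work-up.

**Step 5**
Reactants: 6 furylacetic acid; 7 (R)-4-benzyloxazolidin-2-one
Product: 9 (R)-4-benzyl-3-{2-[4-(1,3-dioxolan-2-yl)furan-2-yl]acetyl}oxazolidin-2-one, via mixed pivalic anhydride 8 (not isolated)
Conditions: PivCl, Et3N, THF, −20 °C; then 7, LiCl, 25 °C
Reagents that add atoms: pivaloyl chloride, CC(C)(C)C(Cl)=O (in 8 only)
Why: N-acylation of the oxazolidinone through the mixed anhydride with LiCl activation is standard for arylacetic acids; the hindered pivaloyl carbonyl is not attacked.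

**Step 6**
Reactants: 9 furylacetyl imide; 10 4-(benzyloxy)-3-methoxybenzaldehyde (O-benzylvanillin, commercial)
Product: 12 (R)-4-benzyl-3-{(2R,3R)-3-[4-(benzyloxy)-3-methoxyphenyl]-2-[4-(1,3-dioxolan-2-yl)furan-2-yl]-3-hydroxypropanoyl}oxazolidin-2-one, via trimethylsilyl ether 11 (not isolated)
Conditions: MgCl2 (20 mol%), Et3N, TMSCl, EtOAc, 23 °C; then Et3N·3HF, THF, 0 °C
Reagents that add atoms: chlorotrimethylsilane, C[Si](C)(C)Cl (in 11 only)
Why: Evans MgCl2-catalysed anti-aldol: the Mg-chelated Z-enolate of the (R)-imide should add to the non-enolisable aryl aldehyde on the face away from the auxiliary benzyl group through a boat-like transition state, setting C3' (R) and C2' (R) anti, while TMSCl traps the aldolate so the addition is not reversed.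

**Step 7**
Reactants: 12 anti-aldol adduct
Product: 13 (1R,2R)-1-[4-(benzyloxy)-3-methoxyphenyl]-2-[4-(1,3-dioxolan-2-yl)furan-2-yl]propane-1,3-diol
Conditions: LiBH4, MeOH (1.2 equiv), THF, 0 °C
Reagents that add atoms: none
Why: Reductive cleavage of the N-acyl oxazolidinone by borohydride at the exocyclic carbonyl gives the primary alcohol without touching the two stereocentres; the auxiliary is recovered.

**Step 8**
Reactants: 13 diol
Product: 14 (1R,2R)-1-[4-(benzyloxy)-3-methoxyphenyl]-2-[4-(1,3-dioxolan-2-yl)furan-2-yl]-3-[(triisopropylsilyl)oxy]propan-1-ol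
Conditions: TIPSCl, imidazole, DMF, 0 → 25 °C
Reagents that add atoms: chlorotriisopropylsilane, CC(C)[Si](Cl)(C(C)C)C(C)C
Why: The bulky silyl chloride reacts selectively at the primary hydroxyl; triisopropylsilyl is used because it resists base-mediated 1,3 O-to-O migration to the secondary alkoxide in step 9.

**Step 9**
Reactants: 14 secondary alcohol; 15 trichloroethylene
Product: 17 (1R,2R)-1-[4-(benzyloxy)-3-methoxyphenyl]-2-[4-(1,3-dioxolan-2-yl)furan-2-yl]-1-(ethynyloxy)-3-[(triisopropylsilyl)oxy]propane, via dichlorovinyl ether 16 (not isolated)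
Conditions: KH, THF, 0 °C; Cl2C=CHCl, −50 → 20 °C; then n-BuLi (2.6 equiv), −78 → −40 °C; MeOH, −78 °C; cold work-up, used at once
Reagents that add atoms: none
Why: Trichloroethylene-based ynol ether synthesis: the potassium alkoxide adds to dichloroacetylene formed in situ to give the (E)-1,2-dichlorovinyl ether, and n-BuLi then effects elimination and Li–Cl exchange to the lithium alkynyl ether, which is protonated cold; the carbinol C–O bond is never broken, so C2' keeps its configuration.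

**Step 10**
Reactants: 17 furan-tethered ethynyl ether
Product: 18 (2R,3R)-2-[4-(benzyloxy)-3-methoxyphenyl]-5-(1,3-dioxolan-2-yl)-3-{[(triisopropylsilyl)oxy]methyl}-2,3-dihydrobenzofuran-7-ol (cis)
Conditions: Ph3PAuNTf2 (3 mol%), CH2Cl2, 4 Å MS, 0 → 20 °C
Reagents that add atoms: none
Why: The cationic monovalent gold centre π-activates the electron-rich ynol ether, whose oxygen-bearing carbon is attacked by furan C2 in a 5-exo-dig closure of the dihydrofuran ring (C7a'–C3a') to give a cyclopropyl gold carbenoid; the furan then opens to a dienone carbenoid, which recloses through an oxepine and its arene oxide valence isomer so that the alkyne terminus bonds to furan C5 (C7'–C6') and the six-membered carbocycle is formed. The closest known reaction is the gold-catalysed furan–yne phenol synthesis, which has been run with alkynyl ether tethers to give 7-hydroxy-2,3-dihydrobenzofurans. No stereocentre is created: C2' and C3' sit on the three-atom tether, take part in no bond change and keep the cis relationship set in step 6. The required regiochemistry, hydroxyl on C7' and not C6', should follow because the arene oxide opens at C6'–O, the resulting cation being delocalised onto C7a' where the ring oxygen O1' stabilises it, and the 1,2,3,5 pattern follows from the 2,4-substitution of the furan. The required chemoselectivity, cyclisation ahead of retro-ene or sigmatropic loss of the secondary benzylic ynol ether and ahead of hydration, is secured by the high reactivity of the ynol ether–furan pair at 0–20 °C under dry, acid-free conditions, with the formyl group masked as a dioxolane that does not deactivate the furan.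

**Step 11**
Reactants: 18 phenol
Product: 20 (2R,3R)-2-[4-(benzyloxy)-3-methoxyphenyl]-7-methoxy-3-{[(triisopropylsilyl)oxy]methyl}-2,3-dihydrobenzofuran-5-carbaldehyde, via methyl ether acetal 19 (not isolated)
Conditions: MeI, K2CO3, acetone, 40 °C; filter; then PPTS, acetone–H2O, 45 °C
Reagents that add atoms: iodomethane, CI; water, O
Why: Williamson methylation of the C7' phenoxide, then mild transacetalisation of the aryl dioxolane; the weak acid does not ionise the benzylic C2'–O1' bond, so the cis ring junction is kept.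

**Step 12**
Reactants: 21 methyl 3-hydroxypropanoate
Product: 22 methyl 3-[(triisopropylsilyl)oxy]propanoate
Conditions: TIPSCl, imidazole, DMF, 25 °C
Reagents that add atoms: chlorotriisopropylsilane, CC(C)[Si](Cl)(C(C)C)C(C)C
Why: Routine silylation of a primary alcohol.

**Step 13**
Reactants: 22 silyloxy ester
Product: 23 3-[(triisopropylsilyl)oxy]propanoic acid
Conditions: LiOH·H2O, THF–H2O, 0 °C; citric acid
Reagents that add atoms: lithium hydroxide, [Li+].[OH-]
Why: Saponification at 0 °C is faster than β-elimination of the hindered silyloxide.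

**Step 14**
Reactants: 23 silyloxy acid; 24 (S)-4-benzyloxazolidin-2-one
Product: 26 (S)-4-benzyl-3-{3-[(triisopropylsilyl)oxy]propanoyl}oxazolidin-2-one, via mixed pivalic anhydride 25 (not isolated)
Conditions: PivCl, Et3N, THF, −20 °C; then 24, LiCl, 25 °C
Reagents that add atoms: pivaloyl chloride, CC(C)(C)C(Cl)=O (in 25 only)
Why: Same mixed-anhydride N-acylation as in step 5.

**Step 15**
Reactants: 26 silyloxypropanoyl imide (2 equiv); 20 aldehyde
Product: 28 (S)-4-benzyl-3-[(2R,3S)-3-Ar'-3-hydroxy-2-{[(triisopropylsilyl)oxy]methyl}propanoyl]oxazolidin-2-one, via trimethylsilyl ether 27 (not isolated)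
Conditions: MgCl2 (20 mol%), Et3N, TMSCl, EtOAc, 23 °C; then Et3N·3HF, THF, 0 °C
Reagents that add atoms: chlorotrimethylsilane, C[Si](C)(C)Cl (in 27 only)
Why: Second Evans MgCl2-catalysed anti-aldol: the chelated Z-enolate of the (S)-imide should add to the aryl aldehyde on the face away from the auxiliary benzyl group, setting C4 and C5 anti (the 4,5-trans pair of the tetrahydrofuran), and the soft enolisation limits β-elimination of the silyloxy group.

**Step 16**
Reactants: 28 anti-aldol adduct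
Product: 29 (2R,3S)-3-Ar'-3-hydroxy-N-methoxy-N-methyl-2-{[(triisopropylsilyl)oxy]methyl}propanamide
Conditions: MeNHOMe·HCl, AlMe3, CH2Cl2, −20 → 0 °C
Reagents that add atoms: N,O-dimethylhydroxylamine hydrochloride, CNOC.Cl
Why: Aluminium amide transamidation of a β-hydroxy N-acyl oxazolidinone to the Weinreb amide is directed by the free hydroxyl to the exocyclic carbonyl and does not epimerise C4.

**Step 17**
Reactants: 29 Weinreb amide; 30 ethynyltrimethylsilane
Product: 31 (4R,5S)-5-Ar'-5-hydroxy-4-{[(triisopropylsilyl)oxy]methyl}-1-(trimethylsilyl)pent-1-yn-3-one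
Conditions: 30, n-BuLi, THF, −78 °C (3.5 equiv LiC≡CSiMe3); then 29, −78 → −20 °C; aq. NH4Cl
Reagents that add atoms: none
Why: Acetylide addition to a Weinreb amide stops at the chelated tetrahedral intermediate, so the ynone is released only on work-up; the excess reagent covers the free hydroxyl.

**Step 18**
Reactants: 31 β-hydroxy ynone
Product: 32 (3S,4R,5S)-5-Ar'-4-{[(triisopropylsilyl)oxy]methyl}-1-(trimethylsilyl)pent-1-yne-3,5-diol
Conditions: Me4NBH(OAc)3, MeCN–AcOH, −30 °C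
Reagents that add atoms: none
Why: Evans–Saksena reduction: hydride is delivered intramolecularly from the C5 alkoxy-borohydride through a chair transition state with the aryl and silyloxymethyl groups equatorial, setting C3 1,3-anti to C5.

**Step 19**
Reactants: 32 anti-1,3-diol
Product: 34 (3S,4S,5S)-5-Ar'-2-methylidene-4-{[(triisopropylsilyl)oxy]methyl}tetrahydrofuran-3-ol, via terminal alkyne 33 (not isolated)
Conditions: K2CO3, MeOH, 0 °C; solvent exchange; then AuCl (5 mol%), K2CO3 (10 mol%), MeCN, 20 °C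
Reagents that add atoms: none
Why: After C-desilylation, monovalent gold activates the terminal alkyne for Markovnikov 5-exo-dig hydroalkoxylation by the C5 hydroxyl (O1–C2 bond), closing the tetrahydrofuran; the carbonate buffer protects the exocyclic enol ether.

**Step 20**
Reactants: 35 4-bromo-2-methoxyphenol
Product: 36 1-(benzyloxy)-4-bromo-2-methoxybenzene
Conditions: BnBr, K2CO3, DMF, 25 °C
Reagents that add atoms: benzyl bromide, BrCc1ccccc1
Why: Williamson benzylation of a phenol.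

**Step 21**
Reactants: 34 exocyclic enol ether; 36 aryl bromide
Product: 38 (2S,3S,4S,5S)-5-Ar'-2-[4-(benzyloxy)-3-methoxybenzyl]-4-{[(triisopropylsilyl)oxy]methyl}tetrahydrofuran-3-ol, via B-alkyl-9-BBN adduct 37 (not isolated)
Conditions: 9-BBN (3 equiv), THF, 0 → 25 °C; then 36, PdCl2(dppf) (5 mol%), aq. K3PO4, DMF, 50 °C
Reagents that add atoms: 9-borabicyclo[3.3.1]nonane, B1C2CCCC1CCC2 (in 37 only)
Why: 9-BBN should add to the exocyclic enol ether with boron on the terminal carbon and hydrogen delivered to C2 from the face opposite the adjacent C3 oxygen and the C5 aryl group, which sets C2 (benzyl cis to the C3 hydroxyl); B-alkyl Suzuki–Miyaura coupling then forms the CH2–aryl bond.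

**Step 22**
Reactants: 38 bis-silyl ether
Product: 39 (2S,3S,4S,5S)-2-[4-(benzyloxy)-3-methoxybenzyl]-5-{(2R,3R)-2-[4-(benzyloxy)-3-methoxyphenyl]-3-(hydroxymethyl)-7-methoxy-2,3-dihydrobenzofuran-5-yl}-4-(hydroxymethyl)tetrahydrofuran-3-ol
Conditions: Bu4NF, THF, 0 → 25 °C
Reagents that add atoms: none
Why: Fluoride cleaves both primary silyl ethers while the phenols are still benzylated, so the cis-dihydrobenzofuran cannot open through a quinone methide under the basic conditions.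

**Step 23**
Reactants: 39 dibenzyl ether
Product: 40 (2S,3S,4S,5S)-5-[(2R,3R)-2-(4-hydroxy-3-methoxyphenyl)-3-(hydroxymethyl)-7-methoxy-2,3-dihydrobenzofuran-5-yl]-2-(4-hydroxy-3-methoxybenzyl)-4-(hydroxymethyl)tetrahydrofuran-3-ol (CNP0179668.1)
Conditions: H2 (1 atm), Pd/C (10%), EtOAc–MeOH, 25 °C, stopped at full conversion
Reagents that add atoms: none
Why: Hydrogenolysis of the two aryl benzyl ethers is fast under neutral conditions and should be complete before the secondary benzylic C–O bonds of the two ring ethers are attacked.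

**Compound list**

1 | 3-furaldehyde | O=Cc1ccoc1 | starting material
2 | 2-(furan-3-yl)-1,3-dioxolane | C1COC(O1)c1ccoc1 | intermediate
3 | 2-[4-(1,3-dioxolan-2-yl)furan-2-yl]-4,4,5,5-tetramethyl-1,3,2-dioxaborolane | CC1(C)OB(OC1(C)C)c1cc(co1)C1OCCO1 | intermediate
4 | ethyl bromoacetate | CCOC(=O)CBr | starting material
5 | ethyl 2-[4-(1,3-dioxolan-2-yl)furan-2-yl]acetate | CCOC(=O)Cc1cc(co1)C1OCCO1 | intermediate
6 | 2-[4-(1,3-dioxolan-2-yl)furan-2-yl]acetic acid | OC(=O)Cc1cc(co1)C1OCCO1 | intermediate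
7 | (R)-4-benzyloxazolidin-2-one | O=C1N[C@H](Cc2ccccc2)CO1 | starting material
8 | mixed anhydride of 6 and pivalic acid | CC(C)(C)C(=O)OC(=O)Cc1cc(co1)C1OCCO1 | intermediate (not isolated)
9 | (R)-4-benzyl-3-{2-[4-(1,3-dioxolan-2-yl)furan-2-yl]acetyl}oxazolidin-2-one | O=C(Cc1cc(co1)C1OCCO1)N1[C@H](Cc2ccccc2)COC1=O | intermediate
10 | 4-(benzyloxy)-3-methoxybenzaldehyde (O-benzylvanillin) | O=Cc1ccc(OCc2ccccc2)c(OC)c1 | starting material
11 | trimethylsilyl ether of 12 | O=C([C@@H](c1cc(co1)C1OCCO1)[C@@H](O[Si](C)(C)C)c1ccc(OCc2ccccc2)c(OC)c1)N1[C@H](Cc2ccccc2)COC1=O | intermediate (not isolated)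
12 | (R)-4-benzyl-3-{(2R,3R)-3-[4-(benzyloxy)-3-methoxyphenyl]-2-[4-(1,3-dioxolan-2-yl)furan-2-yl]-3-hydroxypropanoyl}oxazolidin-2-one | O=C([C@@H](c1cc(co1)C1OCCO1)[C@@H](O)c1ccc(OCc2ccccc2)c(OC)c1)N1[C@H](Cc2ccccc2)COC1=O | intermediate
13 | (1R,2R)-1-[4-(benzyloxy)-3-methoxyphenyl]-2-[4-(1,3-dioxolan-2-yl)furan-2-yl]propane-1,3-diol | OC[C@@H](c1cc(co1)C1OCCO1)[C@@H](O)c1ccc(OCc2ccccc2)c(OC)c1 | intermediate
14 | (1R,2R)-1-[4-(benzyloxy)-3-methoxyphenyl]-2-[4-(1,3-dioxolan-2-yl)furan-2-yl]-3-[(triisopropylsilyl)oxy]propan-1-ol | CC(C)[Si](OC[C@@H](c1cc(co1)C1OCCO1)[C@@H](O)c1ccc(OCc2ccccc2)c(OC)c1)(C(C)C)C(C)C | intermediate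
15 | trichloroethylene | ClC=C(Cl)Cl | starting material
16 | (E)-1,2-dichlorovinyl ether of 14 | CC(C)[Si](OC[C@@H](c1cc(co1)C1OCCO1)[C@@H](O/C(Cl)=C\Cl)c1ccc(OCc2ccccc2)c(OC)c1)(C(C)C)C(C)C | intermediate (not isolated)
17 | (1R,2R)-1-[4-(benzyloxy)-3-methoxyphenyl]-2-[4-(1,3-dioxolan-2-yl)furan-2-yl]-1-(ethynyloxy)-3-[(triisopropylsilyl)oxy]propane | CC(C)[Si](OC[C@@H](c1cc(co1)C1OCCO1)[C@@H](OC#C)c1ccc(OCc2ccccc2)c(OC)c1)(C(C)C)C(C)C | intermediate (key-step precursor)
18 | (2R,3R)-2-[4-(benzyloxy)-3-methoxyphenyl]-5-(1,3-dioxolan-2-yl)-3-{[(triisopropylsilyl)oxy]methyl}-2,3-dihydrobenzofuran-7-ol | O1CCOC1c1cc(O)c2c(c1)[C@H](CO[Si](C(C)C)(C(C)C)C(C)C)[C@H](c1ccc(OCc3ccccc3)c(OC)c1)O2 | intermediate (key-step product)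
19 | 7-O-methyl ether of 18 | O1CCOC1c1cc(OC)c2c(c1)[C@H](CO[Si](C(C)C)(C(C)C)C(C)C)[C@H](c1ccc(OCc3ccccc3)c(OC)c1)O2 | intermediate (not isolated)
20 | (2R,3R)-2-[4-(benzyloxy)-3-methoxyphenyl]-7-methoxy-3-{[(triisopropylsilyl)oxy]methyl}-2,3-dihydrobenzofuran-5-carbaldehyde (Ar'–CHO) | O=Cc1cc(OC)c2c(c1)[C@H](CO[Si](C(C)C)(C(C)C)C(C)C)[C@H](c1ccc(OCc3ccccc3)c(OC)c1)O2 | intermediate
21 | methyl 3-hydroxypropanoate | OCCC(=O)OC | starting material
22 | methyl 3-[(triisopropylsilyl)oxy]propanoate | COC(=O)CCO[Si](C(C)C)(C(C)C)C(C)C | intermediate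
23 | 3-[(triisopropylsilyl)oxy]propanoic acid | OC(=O)CCO[Si](C(C)C)(C(C)C)C(C)C | intermediate
24 | (S)-4-benzyloxazolidin-2-one | O=C1N[C@@H](Cc2ccccc2)CO1 | starting material
25 | mixed anhydride of 23 and pivalic acid | CC(C)(C)C(=O)OC(=O)CCO[Si](C(C)C)(C(C)C)C(C)C | intermediate (not isolated)
26 | (S)-4-benzyl-3-{3-[(triisopropylsilyl)oxy]propanoyl}oxazolidin-2-one | O=C(CCO[Si](C(C)C)(C(C)C)C(C)C)N1[C@@H](Cc2ccccc2)COC1=O | intermediate
27 | trimethylsilyl ether of 28 | O=C([C@H](CO[Si](C(C)C)(C(C)C)C(C)C)[C@H](O[Si](C)(C)C)c1cc(OC)c2c(c1)[C@H](CO[Si](C(C)C)(C(C)C)C(C)C)[C@H](c1ccc(OCc3ccccc3)c(OC)c1)O2)N1[C@@H](Cc2ccccc2)COC1=O | intermediate (not isolated)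
28 | (S)-4-benzyl-3-[(2R,3S)-3-Ar'-3-hydroxy-2-{[(triisopropylsilyl)oxy]methyl}propanoyl]oxazolidin-2-one | O=C([C@H](CO[Si](C(C)C)(C(C)C)C(C)C)[C@H](O)c1cc(OC)c2c(c1)[C@H](CO[Si](C(C)C)(C(C)C)C(C)C)[C@H](c1ccc(OCc3ccccc3)c(OC)c1)O2)N1[C@@H](Cc2ccccc2)COC1=O | intermediate
29 | (2R,3S)-3-Ar'-3-hydroxy-N-methoxy-N-methyl-2-{[(triisopropylsilyl)oxy]methyl}propanamide | CON(C)C(=O)[C@H](CO[Si](C(C)C)(C(C)C)C(C)C)[C@H](O)c1cc(OC)c2c(c1)[C@H](CO[Si](C(C)C)(C(C)C)C(C)C)[C@H](c1ccc(OCc3ccccc3)c(OC)c1)O2 | intermediate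
30 | ethynyltrimethylsilane | C#C[Si](C)(C)C | starting material
31 | (4R,5S)-5-Ar'-5-hydroxy-4-{[(triisopropylsilyl)oxy]methyl}-1-(trimethylsilyl)pent-1-yn-3-one | C[Si](C)(C)C#CC(=O)[C@H](CO[Si](C(C)C)(C(C)C)C(C)C)[C@H](O)c1cc(OC)c2c(c1)[C@H](CO[Si](C(C)C)(C(C)C)C(C)C)[C@H](c1ccc(OCc3ccccc3)c(OC)c1)O2 | intermediate
32 | (3S,4R,5S)-5-Ar'-4-{[(triisopropylsilyl)oxy]methyl}-1-(trimethylsilyl)pent-1-yne-3,5-diol | C[Si](C)(C)C#C[C@@H](O)[C@H](CO[Si](C(C)C)(C(C)C)C(C)C)[C@H](O)c1cc(OC)c2c(c1)[C@H](CO[Si](C(C)C)(C(C)C)C(C)C)[C@H](c1ccc(OCc3ccccc3)c(OC)c1)O2 | intermediate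
33 | C-desilylated terminal alkyne of 32 (same stereocentres) | C#C[C@@H](O)[C@H](CO[Si](C(C)C)(C(C)C)C(C)C)[C@H](O)c1cc(OC)c2c(c1)[C@H](CO[Si](C(C)C)(C(C)C)C(C)C)[C@H](c1ccc(OCc3ccccc3)c(OC)c1)O2 | intermediate (not isolated)
34 | (3S,4S,5S)-5-Ar'-2-methylidene-4-{[(triisopropylsilyl)oxy]methyl}tetrahydrofuran-3-ol | C=C1O[C@H](c2cc(OC)c3c(c2)[C@H](CO[Si](C(C)C)(C(C)C)C(C)C)[C@H](c2ccc(OCc4ccccc4)c(OC)c2)O3)[C@@H](CO[Si](C(C)C)(C(C)C)C(C)C)[C@@H]1O | intermediate
35 | 4-bromo-2-methoxyphenol | COc1cc(Br)ccc1O | starting material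
36 | 1-(benzyloxy)-4-bromo-2-methoxybenzene | COc1cc(Br)ccc1OCc1ccccc1 | intermediate
37 | 9-{[(2S,3S,4S,5S)-5-Ar'-3-hydroxy-4-{[(triisopropylsilyl)oxy]methyl}tetrahydrofuran-2-yl]methyl}-9-borabicyclo[3.3.1]nonane | B1(C2CCCC1CCC2)C[C@@H]3O[C@H](c4cc(OC)c5c(c4)[C@H](CO[Si](C(C)C)(C(C)C)C(C)C)[C@H](c4ccc(OCc6ccccc6)c(OC)c4)O5)[C@@H](CO[Si](C(C)C)(C(C)C)C(C)C)[C@@H]3O | intermediate (not isolated)
38 | (2S,3S,4S,5S)-5-Ar'-2-[4-(benzyloxy)-3-methoxybenzyl]-4-{[(triisopropylsilyl)oxy]methyl}tetrahydrofuran-3-ol | COc1cc(C[C@@H]2O[C@H](c3cc(OC)c4c(c3)[C@H](CO[Si](C(C)C)(C(C)C)C(C)C)[C@H](c3ccc(OCc5ccccc5)c(OC)c3)O4)[C@@H](CO[Si](C(C)C)(C(C)C)C(C)C)[C@@H]2O)ccc1OCc1ccccc1 | intermediate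
39 | (2S,3S,4S,5S)-2-[4-(benzyloxy)-3-methoxybenzyl]-5-{(2R,3R)-2-[4-(benzyloxy)-3-methoxyphenyl]-3-(hydroxymethyl)-7-methoxy-2,3-dihydrobenzofuran-5-yl}-4-(hydroxymethyl)tetrahydrofuran-3-ol | COc1cc(C[C@@H]2O[C@H](c3cc(OC)c4c(c3)[C@H](CO)[C@H](c3ccc(OCc5ccccc5)c(OC)c3)O4)[C@@H](CO)[C@@H]2O)ccc1OCc1ccccc1 | intermediate
40 | (2S,3S,4S,5S)-5-[(2R,3R)-2-(4-hydroxy-3-methoxyphenyl)-3-(hydroxymethyl)-7-methoxy-2,3-dihydrobenzofuran-5-yl]-2-(4-hydroxy-3-methoxybenzyl)-4-(hydroxymethyl)tetrahydrofuran-3-ol | COc1cc(C[C@@H]2O[C@H](c3cc(OC)c4c(c3)[C@H](CO)[C@H](c3ccc(O)c(OC)c3)O4)[C@@H](CO)[C@@H]2O)ccc1O | target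

**Step count**

Total: 23 steps. Longest linear sequence: 19 steps (steps 1–11, 15–19, 21–23).

**Steps most likely to fail**

1. Step 10 (key step). The terminal benzylic ynol ether may fragment by retro-ene loss or sigmatropic shift, or hydrate, before it cyclises, and turnover on the 5-unsubstituted furan may be slow. Fallback: leave the furan–yne route and build the cis-dihydrobenzofuran by rhodium-carbenoid C–H insertion, setting out from aldehyde 10 and returning at 19. Aldehyde 10 is reduced with NaBH4 to [4-(benzyloxy)-3-methoxyphenyl]methanol F1, which PBr3 converts into 1-(benzyloxy)-4-(bromomethyl)-2-methoxybenzene F2. Commercial 5-iodovanillin is O-alkylated with F2 (K2CO3, DMF) to 4-{[4-(benzyloxy)-3-methoxybenzyl]oxy}-3-iodo-5-methoxybenzaldehyde F3, and acetalisation (ethylene glycol, PPTS) gives the dioxolane F4. Coupling of the aryl iodide with ethyl diazoacetate (Pd(PPh3)4, Ag2CO3, Et3N, toluene) gives the aryldiazoacetate F5. Intramolecular insertion of the carbenoid into the benzylic ether C–H bond with Rh2(S-PTTL)4, or its enantiomer, whichever leads to the (2R) series, in toluene at low temperature should give the cis ethyl 2-aryl-2,3-dihydrobenzofuran-3-carboxylate F6. DIBAL-H at −78 °C gives the primary alcohol F7 without epimerising C3', and TIPSCl/imidazole gives 19, which is hydrolysed to 20 as in step 11.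

2. Step 15. The silyloxide may be lost from the magnesium enolate by β-elimination, conversion may be low with the hindered electron-rich aldehyde, or facial control may be poor. Fallback: replace the aldol by an allylboration, setting out from aldehyde 20 and returning at Weinreb amide 29. (E)-But-2-ene-1,4-diol is monosilylated to (E)-4-[(triisopropylsilyl)oxy]but-2-en-1-ol F8, which is borylated (B2pin2, [Pd(MeCN)4](BF4)2 cat., DMSO–MeOH) to the (E)-γ-(silyloxymethyl)allyl pinacolboronate F9. Chiral phosphoric acid catalysis ((S)-TRIP, the antipode of the acid that gives (R)-carbinols from benzaldehyde) of the addition of F9 to 20 through a chair transition state should give the anti homoallylic alcohol F10. Lemieux–Johnson cleavage (OsO4 cat., NaIO4, 2,6-lutidine) gives the β-hydroxy aldehyde F11, Pinnick oxidation (NaClO2, NaH2PO4, 2-methyl-2-butene) gives the β-hydroxy acid F12, and EDC/HOBt coupling with MeNHOMe·HCl gives 29.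

3. Step 6. Anti selectivity may erode, or the acidic furyl-bearing centre may epimerise, with the heteroarylacetyl imide. Fallback: make the syn stereodiad by a boron aldol and correct C2' by inversion, setting out from acid 6 and returning at alcohol 14. Acid 6 is coupled with (S)-4-benzyloxazolidin-2-one 24 as in step 5 to give the (S)-configured imide F13. Its dibutylboron enolate (Bu2BOTf, i-Pr2NEt, CH2Cl2, −78 °C) adds to 10 through a Zimmerman–Traxler chair to give the (2R,3S) syn aldol adduct F14, which is correct at C3' and epimeric at C2'. LiBH4 gives the syn diol F15 and TIPSCl the primary silyl ether F16. Mitsunobu reaction of the benzylic alcohol with 4-nitrobenzoic acid (PPh3, DIAD) gives the inverted 4-nitrobenzoate F17, and K2CO3/MeOH gives 14.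

**Further compounds**

F1 | step 10 | [4-(benzyloxy)-3-methoxyphenyl]methanol | OCc1ccc(OCc2ccccc2)c(OC)c1
F2 | step 10 | 1-(benzyloxy)-4-(bromomethyl)-2-methoxybenzene | BrCc1ccc(OCc2ccccc2)c(OC)c1
F3 | step 10 | 4-{[4-(benzyloxy)-3-methoxybenzyl]oxy}-3-iodo-5-methoxybenzaldehyde | O=Cc1cc(I)c(OCc2ccc(OCc3ccccc3)c(OC)c2)c(OC)c1
F4 | step 10 | 2-(4-{[4-(benzyloxy)-3-methoxybenzyl]oxy}-3-iodo-5-methoxyphenyl)-1,3-dioxolane | C1COC(O1)c1cc(I)c(OCc2ccc(OCc3ccccc3)c(OC)c2)c(OC)c1
F5 | step 10 | ethyl 2-diazo-2-(2-{[4-(benzyloxy)-3-methoxybenzyl]oxy}-5-(1,3-dioxolan-2-yl)-3-methoxyphenyl)acetate | CCOC(=O)C(=[N+]=[N-])c1cc(cc(OC)c1OCc1ccc(OCc2ccccc2)c(OC)c1)C1OCCO1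
F6 | step 10 | ethyl (2R,3S)-2-[4-(benzyloxy)-3-methoxyphenyl]-5-(1,3-dioxolan-2-yl)-7-methoxy-2,3-dihydrobenzofuran-3-carboxylate (cis) | O1CCOC1c1cc(OC)c2c(c1)[C@H](C(=O)OCC)[C@H](c1ccc(OCc3ccccc3)c(OC)c1)O2
F7 | step 10 | {(2R,3R)-2-[4-(benzyloxy)-3-methoxyphenyl]-5-(1,3-dioxolan-2-yl)-7-methoxy-2,3-dihydrobenzofuran-3-yl}methanol | O1CCOC1c1cc(OC)c2c(c1)[C@H](CO)[C@H](c1ccc(OCc3ccccc3)c(OC)c1)O2
F8 | step 15 | (E)-4-[(triisopropylsilyl)oxy]but-2-en-1-ol | CC(C)[Si](OC/C=C/CO)(C(C)C)C(C)C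
F9 | step 15 | (E)-triisopropyl{[4-(4,4,5,5-tetramethyl-1,3,2-dioxaborolan-2-yl)but-2-en-1-yl]oxy}silane | CC(C)[Si](OC/C=C/CB1OC(C)(C)C(C)(C)O1)(C(C)C)C(C)C
F10 | step 15 | (1S,2R)-1-Ar'-2-{[(triisopropylsilyl)oxy]methyl}but-3-en-1-ol (anti) | C=C[C@H](CO[Si](C(C)C)(C(C)C)C(C)C)[C@H](O)c1cc(OC)c2c(c1)[C@H](CO[Si](C(C)C)(C(C)C)C(C)C)[C@H](c1ccc(OCc3ccccc3)c(OC)c1)O2
F11 | step 15 | (2R,3S)-3-Ar'-3-hydroxy-2-{[(triisopropylsilyl)oxy]methyl}propanal | O=C[C@H](CO[Si](C(C)C)(C(C)C)C(C)C)[C@H](O)c1cc(OC)c2c(c1)[C@H](CO[Si](C(C)C)(C(C)C)C(C)C)[C@H](c1ccc(OCc3ccccc3)c(OC)c1)O2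
F12 | step 15 | (2R,3S)-3-Ar'-3-hydroxy-2-{[(triisopropylsilyl)oxy]methyl}propanoic acid | OC(=O)[C@H](CO[Si](C(C)C)(C(C)C)C(C)C)[C@H](O)c1cc(OC)c2c(c1)[C@H](CO[Si](C(C)C)(C(C)C)C(C)C)[C@H](c1ccc(OCc3ccccc3)c(OC)c1)O2
F13 | step 6 | (S)-4-benzyl-3-{2-[4-(1,3-dioxolan-2-yl)furan-2-yl]acetyl}oxazolidin-2-one | O=C(Cc1cc(co1)C1OCCO1)N1[C@@H](Cc2ccccc2)COC1=O
F14 | step 6 | (S)-4-benzyl-3-{(2R,3S)-3-[4-(benzyloxy)-3-methoxyphenyl]-2-[4-(1,3-dioxolan-2-yl)furan-2-yl]-3-hydroxypropanoyl}oxazolidin-2-one (syn) | O=C([C@@H](c1cc(co1)C1OCCO1)[C@H](O)c1ccc(OCc2ccccc2)c(OC)c1)N1[C@@H](Cc2ccccc2)COC1=O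
F15 | step 6 | (1S,2R)-1-[4-(benzyloxy)-3-methoxyphenyl]-2-[4-(1,3-dioxolan-2-yl)furan-2-yl]propane-1,3-diol | OC[C@@H](c1cc(co1)C1OCCO1)[C@H](O)c1ccc(OCc2ccccc2)c(OC)c1
F16 | step 6 | (1S,2R)-1-[4-(benzyloxy)-3-methoxyphenyl]-2-[4-(1,3-dioxolan-2-yl)furan-2-yl]-3-[(triisopropylsilyl)oxy]propan-1-ol | CC(C)[Si](OC[C@@H](c1cc(co1)C1OCCO1)[C@H](O)c1ccc(OCc2ccccc2)c(OC)c1)(C(C)C)C(C)C
F17 | step 6 | (1R,2R)-1-[4-(benzyloxy)-3-methoxyphenyl]-2-[4-(1,3-dioxolan-2-yl)furan-2-yl]-3-[(triisopropylsilyl)oxy]propyl 4-nitrobenzoate | CC(C)[Si](OC[C@@H](c1cc(co1)C1OCCO1)[C@@H](OC(=O)c1ccc(cc1)[N+]([O-])=O)c1ccc(OCc2ccccc2)c(OC)c1)(C(C)C)C(C)C
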